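## The problem

The target is an isoflavanone. Ring A is a benzene ring (C4a to C8a) with hydroxyls at C5 and C7, fused to the oxygen ring C (O1, C2, C3, C4). C3 carries ring B, a 2'-hydroxy-4'-methoxyphenyl group with a geranyl chain at C3', between the two oxygens.

The only stereocentre is C3 (S). It is tertiary, benzylic and alpha to the C4 ketone, so it can direct nothing else. It is lost by enolisation, or by E1cB opening of the O1–C2 bond, in base, and by enolisation in warm acid. It must therefore be created late and kept near neutrality afterwards.

The geranyl chain has two trisubstituted alkenes, one of fixed E geometry, next to a phenol. This rules out hydrogenolysis, electrophilic halogen, peracids and strong acid, the last because the 2'-hydroxyl cyclises onto the chain. Ring B needs four contiguous substituents, and three phenols must end free, the 5-hydroxyl chelated to the ketone.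

The feature that opens the key step is the 1,3-relation of the C5 and C7 oxygens on a ring that shares the C4a–C8a bond with a 4-pyranone. C4a is alpha and C8a is beta to the C4 carbonyl, so in a 2,3-dihydro-4H-pyran-4-one this bond is an enone double bond. A 1,3-dioxygenated four-carbon diene can add across it and the adduct can be aromatised.

## Retrosynthesis

**Target 26 from 25.** The last cut is the acetal C–O bond at the 2'-oxygen. The methoxymethyl (MOM) group is kept to the end because it directs both ring metalations of ring B and because an ortho alkoxy group, not a free phenol, should flank C3 when the stereocentre is set. The forward step must remove one aryl acetal without enolising C3 and without letting the freed phenol add to the geranyl alkene.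

**25 from 24, and 24 from 22.** The C3–H bond is cut. Racemic ketone 22 is converted to the achiral tris(allyl carbonate) 24, whose enol carbonate gives a chiral palladium enolate that is protonated at C3. This is preferred to an asymmetric reduction of an isoflavone, which would have to spare the geranyl alkenes, and to a resolution, because all of the racemate is converted and the same palladium step removes the two ring A carbonates. The forward step must give high face selectivity in the protonation and complete deallylation.

**22 from 16 and 19 (key disconnection).** C4a–C5 and C8–C8a are cut, so ring A is removed entirely. What remains is the monocyclic sulfinyl dihydropyranone 16 and the four-carbon diene 19. The neighbouring cut, C4–C4a acylation of a preformed 1,3,5-trioxygenated benzene, needs either strong acid, which the geranyl chain and the acetal do not survive, or a fully protected aryl metal followed by differentiation of four phenol protecting groups. Building ring A instead delivers the C5 and C7 phenols free and distinct from the protected 2'-oxygen. The forward reaction must add the diene to a push–pull alkene with the right regiochemistry, lose the sulfinyl group and methanol, and leave C3–H and the geranyl alkenes alone. C3 may stay racemic because the next steps are stereoconvergent.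

**16 from 13.** The O1–C6 bond of the pyranone is cut and C6 is removed as a one-carbon unit. Keto sulfoxide 13 takes up this carbon as an enaminone (14), and the primary alcohol freed from its silyl ether (15) closes the ring with loss of the amine. This puts the sulfinyl group on the alpha carbon of the enone without any oxidation near the alkenes.

**13 from 10 and 11.** The acyl–CH2S bond is cut. Ester 10 acylates the carbanion 12 of racemic methyl p-tolyl sulfoxide 11. Racemic sulfoxide suffices because sulfur is lost in the key step.

**10 from 9, 9 from 8, 8 from 7.** The C2–C3 bond is cut by a one-carbon aldol (8 to 9), and the alcohol is masked as a triethylsilyl (TES) ether (10) that mild acid later removes. The aryl–CH2 bond is cut to aryl iodide 7 and a zinc ester enolate. This is one step, whereas homologation of a benzaldehyde would take three or four.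

**7 from 5, 5 from 2 and 3, 2 from 1.** Two successive directed metalations build ring B. The first takes place at the carbon between the two oxygens of 2 (via aryllithium 4) and brings in geranyl bromide 3. The second takes place ortho to the acetal of 5 (via aryllithium 6) and brings in iodine. Electrophilic substitution would give the wrong regiochemistry and attack the alkenes. Compound 2 comes from 3-methoxyphenol 1.

**19 from 18, 18 from 17.** Diene 19 is the bis(silyl) derivative of the dianion of methyl acetoacetate 17, made by two silylations through enol ether 18.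

## Roads not taken

**Alternative 1:** The cut goes through ring B. C1'–C2', C2'–C3' and C4'–C5' are broken, so ring B arises from the chromonyl diazo ketone A2 and the geranyl-bearing methoxyalkyne A3. In the forward sense, irradiation of A2 causes Wolff rearrangement to a vinylketene, which adds A3 in a [2+2] fashion. The cyclobutenone opens, recloses by six-electron electrocyclisation and tautomerises to the isoflavone A1 (Danheiser benzannulation).
- Merits: the crowded 1',2',3',4' pattern is written into acyclic partners, the regiochemistry follows from the polarity of the ynol ether, three C–C bonds form at once, and the 2'-hydroxyl is formed free.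
- Weak points: A3 is a skipped enyne ynol ether whose doubly activated CH2 invites isomerisation. A2 puts a diazo ketone beside a chromone that absorbs in the same ultraviolet region and is itself a Michael acceptor. A1 is an isoflavone, so C3 must still be made by an enantioselective reduction of C2=C3 that spares the geranyl alkenes and stops at the ketone, and two ring A acetals must then be removed in acid.
- Comparison: this road is better in convergence, in bonds formed per step and in the handling of the 2'-hydroxyl. The chosen plan offers in return a ring B made in three ordinary operations from 1, no diazo compound, ynol ether or photochemistry, and a C3 set by enolate protonation from 22, which has closer precedent on 3-aryl chromanones than conjugate reduction of A1.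

**Alternative 2:** The cut is the C2–C3 bond alone. Ring C closes from the diazo deoxybenzoin A5, in which a methoxy group on ring A supplies C2. A chiral dirhodium tetracarboxylate catalyst converts A5 to a carbenoid at C3 that inserts into a C–H bond of that methoxy group and gives the tris(silyl) isoflavanone A4.
- Merits: ring closure and the C3 stereocentre come from one catalytic step, both arenes enter intact, and the step count is clearly lower than in the chosen plan.
- Weak points: the insertion must form a six-membered ring, while attack on the methoxy oxygen gives an oxonium ylide and, after a 1,2-shift, a benzofuranone. The ortho silyloxy oxygen of ring B and the two geranyl alkenes are further traps for the carbenoid. The new centre sits at the former carbenoid carbon, so any stepwise character, or fluoride in the threefold desilylation, endangers it.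
- Comparison: if it works, this is the shortest route and the chosen plan cannot match it in step economy. The chosen plan separates ring construction (steps 8 and 11) from stereocontrol (step 13), so a poor enantioselective step does not cost the skeleton, and its stereo-determining step can be repeated on material returned to 24. It also keeps electrophilic carbenoids away from the geranyl chain.

**Alternative 3:** The cut removes C4 as a one-carbon unit. C4a–C4 and C4–C3 are broken, giving the iodoarene A7, the tosylhydrazone A8 and a carbonyl ligand on palladium. In the forward sense a zerovalent palladium phosphine catalyst adds to A7 and carbonyl insertion gives an aroyl palladium species. The diazo compound released from A8 by base then forms a carbene that inserts, and beta-hydride elimination gives the 2-aryl enone A6.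
- Merits: it is the most convergent of the four roads; the whole carbon skeleton is assembled in one step from two arenes.
- Weak points: A7 is a 2,6-dioxygenated, electron-rich iodide, and carbonyl insertion must outrun direct carbene coupling to a 1,1-diarylethene. No ring closes and no stereocentre is set. To reach the isoflavanone, one ortho acetal of ring A must be removed from among four similar acetals before 6-endo oxa-Michael closure. The enone A6 is prone to polymerise, and C3 then arises in an enolate protonation that still needs its own asymmetric solution.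
- Comparison: this road reaches the skeleton faster. The chosen plan offers in return ring A phenols that appear free and already differentiated from the 2'-acetal, a ring C closed before ring A exists, and no selective deprotection. The end game is the same problem in both, so Alternative 3 saves nothing there.

Key step: step 11

## Remarks before the steps

- Ar stands for the ring B group 3-[(2E)-3,7-dimethylocta-2,6-dien-1-yl]-4-methoxy-2-(methoxymethoxy)phenyl.
- Assumption: racemic methyl p-tolyl sulfoxide is used, so 13 to 16 and 20 are stereoisomer mixtures at sulfur and C3. This is harmless because sulfur is lost in step 11 and C3 is reset in steps 12 and 13.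
- Remark: the enantiomer of the PHOX ligand used with Meldrum's acid is chosen so that the (3S)-ketone is formed.
- Remark: phenoxide, alkoxide and enolate salts are treated as ionised forms of the numbered compounds. Carbon–lithium intermediates carry their own numbers.

## Steps

Step 1
Reactants: 1 3-methoxyphenol
Product: 2 1-methoxy-3-(methoxymethoxy)benzene
Conditions: NaH, MOMCl, THF/DMF, 0 °C → rt
Reagents that add atoms: chloromethyl methyl ether (MOMCl), COCCl
Why: O-alkylation of the phenoxide (Williamson type); the acetal directs both later metalations and survives every basic and organometallic step.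

Step 2
Reactants: 2 1-methoxy-3-(methoxymethoxy)benzene; 3 geranyl bromide
Product: 5 2-[(2E)-3,7-dimethylocta-2,6-dien-1-yl]-1-methoxy-3-(methoxymethoxy)benzene, via aryllithium 4 (not isolated)
Conditions: n-BuLi, THF, 0 °C → rt; CuI (10 mol%), then 3, −30 °C → rt
Reagents that add atoms: none
Why: Directed ortho-metalation at the carbon flanked by both oxygens, then copper-catalysed SN2 allylation; displacement at the primary carbon keeps the (E)-alkene of the geranyl unit.

Step 3
Reactants: 5 2-[(2E)-3,7-dimethylocta-2,6-dien-1-yl]-1-methoxy-3-(methoxymethoxy)benzene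
Product: 7 2-[(2E)-3,7-dimethylocta-2,6-dien-1-yl]-4-iodo-1-methoxy-3-(methoxymethoxy)benzene, via aryllithium 6 (not isolated)
Conditions: n-BuLi, TMEDA, THF, 0 °C; ICH2CH2I, −78 °C → rt
Reagents that add atoms: 1,2-diiodoethane, ICCI
Why: Second directed ortho-metalation; the chelating acetal outranks the methoxy group, so the C–H ortho to it (the future C1') is lithiated, and 1,2-diiodoethane iodinates the aryllithium without exposing the alkenes to free iodine.

Step 4
Reactants: 7 2-[(2E)-3,7-dimethylocta-2,6-dien-1-yl]-4-iodo-1-methoxy-3-(methoxymethoxy)benzene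
Product: 8 ethyl 2-Ar-acetate
Conditions: BrZnCH2CO2Et (from BrCH2CO2Et, Zn, THF), Pd2(dba)3 (2.5 mol%), XPhos (6 mol%), THF, 60 °C
Reagents that add atoms: ethyl bromoacetate (as its zinc reagent), CCOC(=O)CBr
Why: Palladium-catalysed cross-coupling of an aryl halide with a Reformatsky reagent; the neutral zinc enolate gives mono-arylation and tolerates the acetal and the alkenes.

Step 5
Reactants: 8 ethyl 2-Ar-acetate
Product: 9 ethyl 2-Ar-3-hydroxypropanoate (racemic)
Conditions: (CH2O)n (1.1 equiv), NaOEt (5 mol%), DMSO, rt
Reagents that add atoms: formaldehyde (from paraformaldehyde), C=O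
Why: Aldol hydroxymethylation of an arylacetate, as in tropic ester synthesis; catalytic matched alkoxide at room temperature should stop at the mono-adduct without dehydration, and the new centre is racemic and of no consequence.

Step 6
Reactants: 9 ethyl 2-Ar-3-hydroxypropanoate (racemic)
Product: 10 ethyl 2-Ar-3-(triethylsilyloxy)propanoate (racemic)
Conditions: TESCl, imidazole, CH2Cl2, 0 °C
Reagents that add atoms: chlorotriethylsilane (TESCl), CC[Si](Cl)(CC)CC
Why: Silylation of a primary alcohol; the silyl ether blocks retro-aldol loss of formaldehyde in step 7 and is removed by the mild acid of step 8.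

Step 7
Reactants: 10 ethyl 2-Ar-3-(triethylsilyloxy)propanoate (racemic); 11 methyl p-tolyl sulfoxide (racemic)
Product: 13 3-Ar-1-[(4-methylphenyl)sulfinyl]-4-(triethylsilyloxy)butan-2-one (diastereomer mixture), via lithiated sulfoxide 12 (not isolated)
Conditions: 11 (2.2 equiv), LiN(i-Pr)2 (2.2 equiv), THF, −78 °C; then 10, −78 → −40 °C; aq. NH4Cl
Reagents that add atoms: none
Why: Claisen-type acylation of an alpha-sulfinyl carbanion by an ester; the second equivalent of carbanion deprotonates the beta-keto sulfoxide as it forms and stops over-addition, and the low temperature favours addition over deprotonation of the benzylic C–H.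

Step 8
Reactants: 13 3-Ar-1-[(4-methylphenyl)sulfinyl]-4-(triethylsilyloxy)butan-2-one (diastereomer mixture)
Product: 16 3-Ar-5-[(4-methylphenyl)sulfinyl]-2,3-dihydro-4H-pyran-4-one (diastereomer mixture), via silyloxy enaminone 14 (not isolated), via hydroxy enaminone 15 (not isolated)
Conditions: Me2NCH(OMe)2, PhMe, 60 °C; evaporate; AcOH/THF/H2O (3:1:1), 40 °C
Reagents that add atoms: N,N-dimethylformamide dimethyl acetal, COC(OC)N(C)C
Why: Condensation of the doubly activated methylene with the amide acetal gives the enaminone. Aqueous acetic acid then cleaves the silyl ether, and the freed alcohol adds to the protonated enaminone and expels dimethylamine (6-endo-trig addition–elimination), the known route from beta-hydroxy enaminones to dihydropyranones.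

Step 9
Reactants: 17 methyl acetoacetate
Product: 18 methyl 3-(trimethylsilyloxy)but-2-enoate
Conditions: TMSCl, Et3N, hexane, rt
Reagents that add atoms: chlorotrimethylsilane (TMSCl), C[Si](C)(C)Cl
Why: O-silylation of the enol of a beta-keto ester.

Step 10
Reactants: 18 methyl 3-(trimethylsilyloxy)but-2-enoate
Product: 19 1-methoxy-1,3-bis(trimethylsilyloxy)buta-1,3-diene
Conditions: LiN(i-Pr)2, THF, −78 °C; TMSCl, −78 °C → rt
Reagents that add atoms: chlorotrimethylsilane (TMSCl), C[Si](C)(C)Cl
Why: Gamma-deprotonation of the silyl enol ether to the dienolate and O-silylation at the ester oxygen give the ketene silyl acetal diene; its geometry is irrelevant because it is lost on aromatisation.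

Step 11
Reactants: 16 3-Ar-5-[(4-methylphenyl)sulfinyl]-2,3-dihydro-4H-pyran-4-one (diastereomer mixture); 19 1-methoxy-1,3-bis(trimethylsilyloxy)buta-1,3-diene
Product: 22 racemic 3-Ar-5,7-dihydroxy-2,3-dihydro-4H-chromen-4-one, via cycloadduct 20 (not isolated), via dienyl silyl ketal 21 (not isolated)
Conditions: 19 (2.5 equiv), PhMe, 0 °C → rt, then 60 °C; then AcOH/H2O/THF, rt
Reagents that add atoms: none
Why: Proposed new method: the electron-rich diene 19 should add across the C5=C6 bond of 16 (the future C4a=C8a), an alkene activated by both the ketone and the sulfinyl group, in a normal-demand [4+2] cycloaddition that forms C8–C8a and C4a–C5 and closes ring A as a six-membered carbocycle; a stepwise Mukaiyama–Michael addition followed by 6-exo-trig acylation of the sulfinyl enolate would reach the same skeleton. In the cis-fused adduct 20 the sulfinyl group and H-8a lie on the same face, so thermal syn elimination of the sulfenic acid gives 21. Mild aqueous acid then hydrolyses the silyl ketal at C5 with loss of methanol and cleaves the C7 silyl ether, and the dienone tautomerises to the 5,7-dihydroxy benzene ring. The closest known reaction type is the Diels–Alder reaction and aromatisation of 1,3-bis(silyloxy)dienes with sulfinyl- or halogen-activated quinones and chromones; a 2,3-dihydro-4H-pyran-4-one has not served in this role. The step needs regioselectivity, and polarisation should secure it: the CH2 terminus of 19, its most nucleophilic carbon, bonds to C8a, the beta carbon of the enone, and the ketene acetal carbon bonds to the sulfinyl-bearing C4a, which places the oxygens at C5 and C7. Chemoselectivity over the two unactivated geranyl alkenes follows from the electron demand of the diene. The centres formed at C4a, C5 and C8a vanish on aromatisation, so no stereocontrol is needed, and C3 is untouched and stays racemic. Ring opening by loss of O1 from the intermediate enolate, the side path known for chromones, is disfavoured here because the leaving group would be an alkoxide.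

Step 12
Reactants: 22 racemic 3-Ar-5,7-dihydroxy-2,3-dihydro-4H-chromen-4-one
Product: 24 3-Ar-2H-chromene-4,5,7-triyl tris(prop-2-en-1-yl) tricarbonate, via bis(allyl carbonate) 23 (not isolated)
Conditions: NaN(SiMe3)2 (2.1 equiv), THF, −78 °C; ClCO2CH2CH=CH2 (2.2 equiv), → 0 °C; recool to −78 °C, NaN(SiMe3)2 (1.2 equiv), TMEDA; ClCO2CH2CH=CH2 (1.3 equiv)
Reagents that add atoms: allyl chloroformate, C=CCOC(=O)Cl
Why: O-acylation of the two phenoxides and then of the sodium enolate of the alpha-aryl ketone by a chloroformate, a hard electrophile that favours oxygen; the enol carbonate makes C3 planar, so the racemic centre is erased.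

Step 13
Reactants: 24 3-Ar-2H-chromene-4,5,7-triyl tris(prop-2-en-1-yl) tricarbonate
Product: 25 (3S)-3-Ar-5,7-dihydroxy-2,3-dihydro-4H-chromen-4-one
Conditions: Pd2(dba)3 (5 mol%), (CF3)3-t-BuPHOX (12.5 mol%, the enantiomer that gives the (3S) product), Meldrum's acid (5 equiv), 1,4-dioxane, 40 °C
Reagents that add atoms: none
Why: Palladium-catalysed decarboxylative asymmetric protonation of an allyl enol carbonate: zerovalent palladium ionises the enol carbonate, carbon dioxide is lost, and the chiral palladium enolate is protonated at C3 by Meldrum's acid on the face left open by the PHOX ligand, which sets the (S)-centre from achiral 24. The two aryl allyl carbonates are cleaved in the same pot by the same ionisation and decarboxylation, and Meldrum's acid takes up the allyl groups. The reaction type is established for tertiary alpha-aryl centres of chroman-4-ones and related cyclic ketones.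

Step 14
Reactants: 25 (3S)-3-Ar-5,7-dihydroxy-2,3-dihydro-4H-chromen-4-one
Product: 26 (3S)-3-{3-[(2E)-3,7-dimethylocta-2,6-dien-1-yl]-2-hydroxy-4-methoxyphenyl}-5,7-dihydroxy-2,3-dihydro-4H-chromen-4-one
Conditions: HCl (1.25 M in MeOH), 0 °C → rt, stopped at full conversion
Reagents that add atoms: none
Why: Acid-catalysed transacetalisation of the aryl methoxymethyl ether to methanol; dilute acid at or below room temperature is chosen so that C3 does not enolise and the freed 2'-hydroxyl does not add to the geranyl alkene or to the C4 ketone.

## Compound list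

1 | 3-methoxyphenol | COc1cccc(O)c1 | starting material
2 | 1-methoxy-3-(methoxymethoxy)benzene | COCOc1cccc(OC)c1 | intermediate
3 | geranyl bromide, (2E)-1-bromo-3,7-dimethylocta-2,6-diene | BrC/C=C(\C)CCC=C(C)C | starting material
4 | [2-methoxy-6-(methoxymethoxy)phenyl]lithium | [Li]c1c(OC)cccc1OCOC | intermediate (not isolated)
5 | 2-[(2E)-3,7-dimethylocta-2,6-dien-1-yl]-1-methoxy-3-(methoxymethoxy)benzene | COCOc1cccc(OC)c1C/C=C(\C)CCC=C(C)C | intermediate
6 | {3-[(2E)-3,7-dimethylocta-2,6-dien-1-yl]-4-methoxy-2-(methoxymethoxy)phenyl}lithium | [Li]c1ccc(OC)c(C/C=C(\C)CCC=C(C)C)c1OCOC | intermediate (not isolated)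
7 | 2-[(2E)-3,7-dimethylocta-2,6-dien-1-yl]-4-iodo-1-methoxy-3-(methoxymethoxy)benzene | COc1ccc(I)c(OCOC)c1C/C=C(\C)CCC=C(C)C | intermediate
8 | ethyl 2-{3-[(2E)-3,7-dimethylocta-2,6-dien-1-yl]-4-methoxy-2-(methoxymethoxy)phenyl}acetate | CCOC(=O)Cc1ccc(OC)c(C/C=C(\C)CCC=C(C)C)c1OCOC | intermediate
9 | ethyl 2-Ar-3-hydroxypropanoate (racemic) | CCOC(=O)C(CO)c1ccc(OC)c(C/C=C(\C)CCC=C(C)C)c1OCOC | intermediate
10 | ethyl 2-Ar-3-(triethylsilyloxy)propanoate (racemic) | CCOC(=O)C(CO[Si](CC)(CC)CC)c1ccc(OC)c(C/C=C(\C)CCC=C(C)C)c1OCOC | intermediate
11 | methyl p-tolyl sulfoxide (racemic), 1-methyl-4-(methylsulfinyl)benzene | Cc1ccc(S(C)=O)cc1 | starting material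
12 | [(4-methylphenyl)sulfinyl]methyllithium | [Li]CS(=O)c1ccc(C)cc1 | intermediate (not isolated)
13 | 3-Ar-1-[(4-methylphenyl)sulfinyl]-4-(triethylsilyloxy)butan-2-one (mixture of diastereomers) | Cc1ccc(S(=O)CC(=O)C(CO[Si](CC)(CC)CC)c2ccc(OC)c(C/C=C(\C)CCC=C(C)C)c2OCOC)cc1 | intermediate
14 | 4-Ar-1-(dimethylamino)-2-[(4-methylphenyl)sulfinyl]-5-(triethylsilyloxy)pent-1-en-3-one | CN(C)C=C(C(=O)C(CO[Si](CC)(CC)CC)c1ccc(OC)c(C/C=C(\C)CCC=C(C)C)c1OCOC)S(=O)c1ccc(C)cc1 | intermediate (not isolated)
15 | 4-Ar-1-(dimethylamino)-5-hydroxy-2-[(4-methylphenyl)sulfinyl]pent-1-en-3-one | CN(C)C=C(C(=O)C(CO)c1ccc(OC)c(C/C=C(\C)CCC=C(C)C)c1OCOC)S(=O)c1ccc(C)cc1 | intermediate (not isolated)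
16 | 3-Ar-5-[(4-methylphenyl)sulfinyl]-2,3-dihydro-4H-pyran-4-one (racemic at C3, both sulfur configurations) | O=C1C(S(=O)c2ccc(C)cc2)=COCC1c1ccc(OC)c(C/C=C(\C)CCC=C(C)C)c1OCOC | intermediate
17 | methyl acetoacetate | COC(=O)CC(C)=O | starting material
18 | methyl 3-(trimethylsilyloxy)but-2-enoate | COC(=O)C=C(C)O[Si](C)(C)C | intermediate
19 | 1-methoxy-1,3-bis(trimethylsilyloxy)buta-1,3-diene | COC(O[Si](C)(C)C)=CC(=C)O[Si](C)(C)C | intermediate
20 | 3-Ar-5-methoxy-4a-[(4-methylphenyl)sulfinyl]-5,7-bis(trimethylsilyloxy)-2,3,4a,5,8,8a-hexahydro-4H-chromen-4-one (cis-fused, mixture of diastereomers) | COC1(O[Si](C)(C)C)C=C(O[Si](C)(C)C)CC2OCC(c3ccc(OC)c(C/C=C(\C)CCC=C(C)C)c3OCOC)C(=O)C12S(=O)c1ccc(C)cc1 | intermediate (not isolated)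
21 | 3-Ar-5-methoxy-5,7-bis(trimethylsilyloxy)-2,3,5,8-tetrahydro-4H-chromen-4-one | COC1(O[Si](C)(C)C)C=C(O[Si](C)(C)C)CC2=C1C(=O)C(c1ccc(OC)c(C/C=C(\C)CCC=C(C)C)c1OCOC)CO2 | intermediate (not isolated)
22 | racemic 3-Ar-5,7-dihydroxy-2,3-dihydro-4H-chromen-4-one | COc1ccc(C2COc3cc(O)cc(O)c3C2=O)c(OCOC)c1C/C=C(\C)CCC=C(C)C | intermediate
23 | racemic 3-Ar-4-oxo-3,4-dihydro-2H-chromene-5,7-diyl bis(prop-2-en-1-yl) dicarbonate | COc1ccc(C2COc3cc(OC(=O)OCC=C)cc(OC(=O)OCC=C)c3C2=O)c(OCOC)c1C/C=C(\C)CCC=C(C)C | intermediate (not isolated)
24 | 3-Ar-2H-chromene-4,5,7-triyl tris(prop-2-en-1-yl) tricarbonate | C=CCOC(=O)OC1=C(c2ccc(OC)c(C/C=C(\C)CCC=C(C)C)c2OCOC)COc2cc(OC(=O)OCC=C)cc(OC(=O)OCC=C)c21 | intermediate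
25 | (3S)-3-Ar-5,7-dihydroxy-2,3-dihydro-4H-chromen-4-one | COc1ccc([C@H]2COc3cc(O)cc(O)c3C2=O)c(OCOC)c1C/C=C(\C)CCC=C(C)C | intermediate
26 | (3S)-3-{3-[(2E)-3,7-dimethylocta-2,6-dien-1-yl]-2-hydroxy-4-methoxyphenyl}-5,7-dihydroxy-2,3-dihydro-4H-chromen-4-one (CNP0303304.1) | COc1ccc([C@H]2COc3cc(O)cc(O)c3C2=O)c(O)c1C/C=C(\C)CCC=C(C)C | target

## Step count and risk

Total step count: 14. Longest linear sequence: 12 steps (steps 1 to 8 and 11 to 14). The diene arm (steps 9 and 10) joins at step 11.

**Step 11 (key step).**
- Risk: the ring oxygen donates into the enone and may make the alkene too unreactive, so that the diene decomposes on warming before it adds. The central carbon of the diene may react instead of the ketene acetal terminus, or the ring may open at O1 after the first bond is formed.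
- Fallback (known chemistry): ring A is taken ready-made. The route leaves at aryl iodide 7. Commercial 5,7-dihydroxychroman-4-one is protected (MOMCl, NaH) to 5,7-bis(methoxymethoxy)chroman-4-one F1. Palladium-catalysed ketone alpha-arylation of F1 with 7 (Pd2(dba)3, XPhos, NaOt-Bu, toluene) gives the racemic tris(methoxymethyl) isoflavanone F2. Enolisation and O-acylation with allyl chloroformate give the allyl enol carbonate F3. Decarboxylative asymmetric protonation as in step 13 gives the (S)-tris(methoxymethyl) isoflavanone F4, and methanolic HCl removes the three acetals. The route is rejoined at 26.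

**Step 13.**
- Risk: the phenols freed in the same pot may act as proton shuttles outside the ligand pocket and erode the enantioselectivity. Re-allylation of the phenoxides may slow the deallylation.
- Fallback: the centre is set by reduction instead of protonation. From 22, the two ring A phenols are protected (MOMCl, NaH) to give F2. Asymmetric transfer hydrogenation with dynamic kinetic resolution (RuCl[(S,S)-TsDPEN](p-cymene) or its enantiomer, whichever gives the (3S,4S)-alcohol, HCO2H/Et3N) gives the cis-isoflavan-4-ol F5. Buffered Dess–Martin oxidation returns the ketone as F4 without touching C3, and methanolic HCl gives 26. This bypasses steps 12 to 14.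

**Step 7.**
- Risk: the sulfinyl carbanion may deprotonate the benzylic alpha C–H of the ester instead of adding. Beta-elimination of silanolate from the resulting enolate would then consume the ester.
- Fallback: the carbanion is added to an aldehyde, which reacts far faster than an ester. From 10, i-Bu2AlH at −78 °C gives the aldehyde F6. Addition of 12 at −78 °C gives the beta-hydroxy sulfoxide F7, and Dess–Martin oxidation gives 13.

**Step 14.**
- Risk: acid-catalysed enolisation may erode the configuration at C3. The freed 2'-hydroxyl may cyclise onto the geranyl alkene or onto C4.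
- Fallback: the acetal is removed before the stereocentre exists. From 22, methanolic HCl gives the racemic triol F8, where slow and mild conditions cost no configuration. Exhaustive acylation with allyl chloroformate gives the tetrakis(allyl carbonate) F9. The palladium-catalysed decarboxylative protonation with fourfold deallylation then gives 26 as the last step. Its weakness is a free 2'-phenol next to the enolate during protonation.

**Step 3.**
- Risk: the base may remove a proton from the benzylic and allylic CH2 of the geranyl chain, or from the position ortho to the methoxy group, instead of the position ortho to the acetal.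
- Fallback: the halogen is in place before the chain. From geranyl bromide 3 and commercial 2-bromo-5-methoxyphenol, protection (MOMCl, NaH) gives 1-bromo-4-methoxy-2-(methoxymethoxy)benzene F10. Deprotonation between the two oxygens with lithium 2,2,6,6-tetramethylpiperidide at −78 °C and copper-catalysed allylation with 3 give the aryl bromide F11. The zinc enolate coupling of step 4 then gives 8.

## Further compounds

F1 | step 11 | 5,7-bis(methoxymethoxy)-2,3-dihydro-4H-chromen-4-one | COCOc1cc(OCOC)c2C(=O)CCOc2c1
F2 | step 11 | racemic 3-Ar-5,7-bis(methoxymethoxy)-2,3-dihydro-4H-chromen-4-one | COc1ccc(C2COc3cc(OCOC)cc(OCOC)c3C2=O)c(OCOC)c1C/C=C(\C)CCC=C(C)C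
F3 | step 11 | 3-Ar-5,7-bis(methoxymethoxy)-2H-chromen-4-yl prop-2-en-1-yl carbonate | C=CCOC(=O)OC1=C(c2ccc(OC)c(C/C=C(\C)CCC=C(C)C)c2OCOC)COc2cc(OCOC)cc(OCOC)c21
F4 | step 11 | (3S)-3-Ar-5,7-bis(methoxymethoxy)-2,3-dihydro-4H-chromen-4-one | COc1ccc([C@H]2COc3cc(OCOC)cc(OCOC)c3C2=O)c(OCOC)c1C/C=C(\C)CCC=C(C)C
F5 | step 13 | (3S,4S)-3-Ar-5,7-bis(methoxymethoxy)-3,4-dihydro-2H-chromen-4-ol (cis) | COc1ccc([C@H]2COc3cc(OCOC)cc(OCOC)c3[C@H]2O)c(OCOC)c1C/C=C(\C)CCC=C(C)C
F6 | step 7 | 2-Ar-3-(triethylsilyloxy)propanal (racemic) | O=CC(CO[Si](CC)(CC)CC)c1ccc(OC)c(C/C=C(\C)CCC=C(C)C)c1OCOC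
F7 | step 7 | 3-Ar-1-[(4-methylphenyl)sulfinyl]-4-(triethylsilyloxy)butan-2-ol (mixture of diastereomers) | Cc1ccc(S(=O)CC(O)C(CO[Si](CC)(CC)CC)c2ccc(OC)c(C/C=C(\C)CCC=C(C)C)c2OCOC)cc1
F8 | step 14 | racemic 3-{3-[(2E)-3,7-dimethylocta-2,6-dien-1-yl]-2-hydroxy-4-methoxyphenyl}-5,7-dihydroxy-2,3-dihydro-4H-chromen-4-one | COc1ccc(C2COc3cc(O)cc(O)c3C2=O)c(O)c1C/C=C(\C)CCC=C(C)C
F9 | step 14 | 3-{3-[(2E)-3,7-dimethylocta-2,6-dien-1-yl]-4-methoxy-2-[(prop-2-en-1-yloxy)carbonyloxy]phenyl}-2H-chromene-4,5,7-triyl tris(prop-2-en-1-yl) tricarbonate | C=CCOC(=O)OC1=C(c2ccc(OC)c(C/C=C(\C)CCC=C(C)C)c2OC(=O)OCC=C)COc2cc(OC(=O)OCC=C)cc(OC(=O)OCC=C)c21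
F10 | step 3 | 1-bromo-4-methoxy-2-(methoxymethoxy)benzene | COCOc1cc(OC)ccc1Br
F11 | step 3 | 1-bromo-3-[(2E)-3,7-dimethylocta-2,6-dien-1-yl]-4-methoxy-2-(methoxymethoxy)benzene | COc1ccc(Br)c(OCOC)c1C/C=C(\C)CCC=C(C)C
A1 | alternative 1 | 3-{3-[(2E)-3,7-dimethylocta-2,6-dien-1-yl]-2-hydroxy-4-methoxyphenyl}-5,7-bis(methoxymethoxy)-4H-chromen-4-one | COc1ccc(-c2coc3cc(OCOC)cc(OCOC)c3c2=O)c(O)c1C/C=C(\C)CCC=C(C)C
A2 | alternative 1 | (3E)-4-[5,7-bis(methoxymethoxy)-4-oxo-4H-chromen-3-yl]-1-diazobut-3-en-2-one | [N-]=[N+]=CC(=O)/C=C/c1coc2cc(OCOC)cc(OCOC)c2c1=O
A3 | alternative 1 | (4E)-1-methoxy-5,9-dimethyldeca-4,8-dien-1-yne | COC#CC/C=C(\C)CCC=C(C)C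
A4 | alternative 2 | (3S)-5,7-bis(tert-butyldimethylsilyloxy)-3-{2-(tert-butyldimethylsilyloxy)-3-[(2E)-3,7-dimethylocta-2,6-dien-1-yl]-4-methoxyphenyl}-2,3-dihydro-4H-chromen-4-one | COc1ccc([C@H]2COc3cc(O[Si](C)(C)C(C)(C)C)cc(O[Si](C)(C)C(C)(C)C)c3C2=O)c(O[Si](C)(C)C(C)(C)C)c1C/C=C(\C)CCC=C(C)C
A5 | alternative 2 | 1-[2,4-bis(tert-butyldimethylsilyloxy)-6-methoxyphenyl]-2-{2-(tert-butyldimethylsilyloxy)-3-[(2E)-3,7-dimethylocta-2,6-dien-1-yl]-4-methoxyphenyl}-2-diazoethan-1-one | COc1cc(O[Si](C)(C)C(C)(C)C)cc(O[Si](C)(C)C(C)(C)C)c1C(=O)C(=[N+]=[N-])c1ccc(OC)c(C/C=C(\C)CCC=C(C)C)c1O[Si](C)(C)C(C)(C)C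
A6 | alternative 3 | 2-Ar-1-[2,4,6-tris(methoxymethoxy)phenyl]prop-2-en-1-one | C=C(C(=O)c1c(OCOC)cc(OCOC)cc1OCOC)c1ccc(OC)c(C/C=C(\C)CCC=C(C)C)c1OCOC
A7 | alternative 3 | 2-iodo-1,3,5-tris(methoxymethoxy)benzene | COCOc1cc(OCOC)c(I)c(OCOC)c1
A8 | alternative 3 | N'-(1-Ar-ethylidene)-4-methylbenzenesulfonohydrazide | CC(=NNS(=O)(=O)c1ccc(C)cc1)c1ccc(OC)c(C/C=C(\C)CCC=C(C)C)c1OCOC
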